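**Retrosynthetic overview**

- Numbering used: oxolane ring O1, C2 (dienyl), C3 (OH), C4 (CH2), C5 (CH3). The (1E,3E)-diene is cut at its central single bond, giving an (E)-alkenylboronate that carries the oxolane (8) and an (E)-iodoalkene that carries the isocoumarin (16); one silyl ether is removed last.
- Enabling feature: C5 of the oxolane ring carries only the ring oxygen O1, a methyl group and the unsubstituted ring carbon C4. O1–C5(CH3) is therefore an acetate ester of the C2 oxygen in disguise, and C4 is the inner carbon of a vinyl group on carbinol carbon C3. The oxolane ring is closed between C4 and C5 by titanium-mediated ester carbonyl–olefin metathesis of a plain acetate, at the 2,3-dihydrofuran oxidation level.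
- The acetate comes in two steps from twofold-symmetric (3R,4R)-hexa-1,5-diene-3,4-diol, which supplies C2, C3, C4, both stereocentres C2 and C3, and the first two diene carbons.
- C5 is set after ring closure by ionic hydrogenation of the cyclic enol ether (hydride cis to the C3 oxygen); cross-metathesis then turns the C2 vinyl group into the boronate.
- Ring order: the isocoumarin lactone ring is built separately (lateral lithiation and acylation of a chlorinated orsellinate, then enol lactonization); the oxolane ring is built in step 3; no ring is formed after fragment union.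

Key step: step 3

Assumption: (3R,4R)-hexa-1,5-diene-3,4-diol is taken as purchasable (it is otherwise reached from D-mannitol in a short known sequence).

**Route**

Step 1
Reactants: 1 (3R,4R)-hexa-1,5-diene-3,4-diol
Product: 2 (3R,4R)-4-[(tert-butyldimethylsilyl)oxy]hexa-1,5-dien-3-ol
Conditions: NaH (1.0 equiv), THF, 0 °C; TBSCl (1.0 equiv), 0 → 23 °C
Reagents that add atoms: tert-butyldimethylsilyl chloride, CC(C)(C)[Si](C)(C)Cl
Why: Monosilylation of a symmetric diol through its monosodium alkoxide (O-silylation); the two hydroxyl groups are homotopic through the twofold axis, so only one mono-ether exists, silyl migration is degenerate and no stereocentre is touched.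

Step 2
Reactants: 2 (3R,4R)-4-[(tert-butyldimethylsilyl)oxy]hexa-1,5-dien-3-ol
Product: 3 (3R,4R)-4-[(tert-butyldimethylsilyl)oxy]hexa-1,5-dien-3-yl acetate
Conditions: Ac2O, pyridine, DMAP (cat.), CH2Cl2, 0 → 23 °C
Reagents that add atoms: acetic anhydride, CC(=O)OC(C)=O
Why: DMAP-catalysed acylation of the remaining secondary alcohol with retention at the carbinol carbon; the acetyl group brings in the two carbons that become C5 and its methyl group.

Step 3
Reactants: 3 (3R,4R)-4-[(tert-butyldimethylsilyl)oxy]hexa-1,5-dien-3-yl acetate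
Product: 5 tert-butyl{[(2R,3R)-2-ethenyl-5-methyl-2,3-dihydrofuran-3-yl]oxy}dimethylsilane, via dichlorotitanium alkylidene 4 (not isolated)
Conditions: TiCl4, TMEDA, Zn, PbCl2 (cat.), CH3CHBr2 (all in excess), THF/CH2Cl2, 0 → 65 °C; aq. K2CO3 work-up
Reagents that add atoms: none
Why: The reduced titanium ethylidene made in the flask (Takai–Utimoto type reagent) first exchanges alkylidenes with a terminal vinyl group by olefin metathesis (loss of propene); the substrate-bound alkylidene 4 at C4 then adds across the acetate carbonyl C5 in a [2+2] sense and the oxatitanacyclobutane cycloreverts, so C4 and C5 are joined as the endocyclic double bond of the 2,3-dihydrofuran while the carbonyl oxygen leaves on titanium. The closest known reaction type is the olefinic ester cyclization of alkenyl esters to cyclic enol ethers with titanium alkylidenes (carbonyl–olefin ring-closing metathesis). The oxolane ring is closed as a five-membered ring-closing carbonyl olefination in which both reacting carbons, C4 and C5, become ring members. No stereocentre is formed: C2 and C3 are carried unchanged from diol 1, and C5 is left sp2 on purpose, to be set in step 4. The selectivity needed is between the two vinyl groups and is secured by ring size: only the vinyl group on the silyloxy carbon can reach the acetate through a five-membered ring, whereas the alkylidene of the other vinyl group would have to close a four-membered ring and can only revert. The silyl ether and the trisubstituted enol ether product should not react further with the reagent.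

Step 4
Reactants: 5 tert-butyl{[(2R,3R)-2-ethenyl-5-methyl-2,3-dihydrofuran-3-yl]oxy}dimethylsilane
Product: 7 tert-butyl{[(2R,3R,5R)-2-ethenyl-5-methyloxolan-3-yl]oxy}dimethylsilane, via oxocarbenium trifluoroacetate 6 (not isolated)
Conditions: Et3SiH (5 equiv), CF3CO2H (2 equiv), CH2Cl2, −78 → −40 °C
Reagents that add atoms: none
Why: Ionic hydrogenation: protonation of the enol ether at C4 gives the 2-methyl oxocarbenium ion 6, whose favoured envelope has the C3 silyloxy group pseudoaxial and the C2 vinyl group pseudoequatorial, and hydride adds from the inside face, cis to the C3 oxygen (the 1,3-cis rule for 3-alkoxy five-membered oxocarbenium ions), so the C5 methyl group ends trans to both ring substituents, which is (5R).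

Step 5
Reactants: 7 tert-butyl{[(2R,3R,5R)-2-ethenyl-5-methyloxolan-3-yl]oxy}dimethylsilane
Product: 8 2-[(E)-2-{(2R,3R,5R)-3-[(tert-butyldimethylsilyl)oxy]-5-methyloxolan-2-yl}ethenyl]-4,4,5,5-tetramethyl-1,3,2-dioxaborolane
Conditions: CH2=CH–Bpin (3 equiv), second-generation Hoveyda–Grubbs catalyst RuCl2(H2IMes)(=CH-C6H4-2-OiPr) (5 mol %), CH2Cl2, 40 °C
Reagents that add atoms: vinylboronic acid pinacol ester, C=CB1OC(C)(C)C(C)(C)O1
Why: Olefin cross-metathesis of the terminal alkene with a vinylboronate; the bulky boronate and equilibration of the product should favour the (E)-alkenylboronate, and the ring stereocentres take no part.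

Step 6
Reactants: 9 methyl 2,4-dimethoxy-6-methylbenzoate
Product: 10 methyl 3-chloro-4,6-dimethoxy-2-methylbenzoate
Conditions: SO2Cl2 (1.05 equiv), CH2Cl2, 0 °C
Reagents that add atoms: sulfuryl chloride, ClS(Cl)(=O)=O
Why: Electrophilic aromatic chlorination; the ring position next to the methyl group is para to one methoxy group and ortho to the other and should react in preference to the position flanked by both methoxy groups, which places chlorine at the future C5 of the isocoumarin.

Step 7
Reactants: 10 methyl 3-chloro-4,6-dimethoxy-2-methylbenzoate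
Product: 12 methyl 3-chloro-2-(3,3-diethoxy-2-oxopropyl)-4,6-dimethoxybenzoate, via benzylic lithium compound 11 (not isolated)
Conditions: LDA (2.2 equiv), THF, −78 °C; ethyl diethoxyacetate (1.2 equiv), −78 → −40 °C; aq. NH4Cl
Reagents that add atoms: ethyl 2,2-diethoxyacetate, CCOC(=O)C(OCC)OCC
Why: Lateral (benzylic) lithiation of the ortho-toluate gives the ester-stabilised anion 11, which undergoes Claisen-type C-acylation by the ester; the doubly ortho-substituted benzoate resists self-condensation and the second equivalent of base holds the product as its enolate against over-addition.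

Step 8
Reactants: 12 methyl 3-chloro-2-(3,3-diethoxy-2-oxopropyl)-4,6-dimethoxybenzoate
Product: 14 5-chloro-6,8-dimethoxy-1-oxo-1H-isochromene-3-carbaldehyde, via isocoumarin diethyl acetal 13 (not isolated)
Conditions: p-TsOH·H2O (10 mol %), toluene, 90 °C; then 2 M HCl, THF, 23 °C
Reagents that add atoms: water, O
Why: Acid-catalysed enol lactonization (the enol oxygen of the benzylic ketone acylates the neighbouring methyl ester, 6-exo-trig) closes the isocoumarin ring to acetal 13, whose acetal now sits on an enol-ether carbon and should hydrolyse readily to the aldehyde.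

Step 9
Reactants: 14 5-chloro-6,8-dimethoxy-1-oxo-1H-isochromene-3-carbaldehyde
Product: 15 5-chloro-3-[(E)-2-iodoethenyl]-6,8-dimethoxy-1H-isochromen-1-one
Conditions: CrCl2 (8 equiv), CHI3 (3 equiv), THF/1,4-dioxane, 0 → 23 °C
Reagents that add atoms: iodoform, IC(I)I
Why: Takai olefination; the geminal dichromium carbenoid adds to the aldehyde and anti elimination gives the (E)-iodoalkene, while the lactone and the aryl chloride are inert to CrCl2.

Step 10
Reactants: 15 5-chloro-3-[(E)-2-iodoethenyl]-6,8-dimethoxy-1H-isochromen-1-one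
Product: 16 5-chloro-6,8-dihydroxy-3-[(E)-2-iodoethenyl]-1H-isochromen-1-one
Conditions: BBr3 (6 equiv), CH2Cl2, −78 → 23 °C; then MeOH, H2O
Reagents that add atoms: none
Why: Lewis-acid cleavage of both aryl methyl ethers (the peri 8-methoxy first, helped by chelation to the lactone carbonyl); the enol lactone and the conjugated, electron-poor iodoalkene should survive.

Step 11
Reactants: 8 2-[(E)-2-{(2R,3R,5R)-3-[(tert-butyldimethylsilyl)oxy]-5-methyloxolan-2-yl}ethenyl]-4,4,5,5-tetramethyl-1,3,2-dioxaborolane; 16 5-chloro-6,8-dihydroxy-3-[(E)-2-iodoethenyl]-1H-isochromen-1-one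
Product: 17 3-[(1E,3E)-4-{(2R,3R,5R)-3-[(tert-butyldimethylsilyl)oxy]-5-methyloxolan-2-yl}buta-1,3-dien-1-yl]-5-chloro-6,8-dihydroxy-1H-isochromen-1-one
Conditions: Pd(dppf)Cl2 (5 mol %), K3PO4 (5 equiv), degassed THF/H2O (10:1), 45 °C
Reagents that add atoms: none
Why: Suzuki–Miyaura coupling of an alkenylboronate with an alkenyl iodide proceeds with retention at both double bonds and gives the (1E,3E)-diene; the phenols react as phenoxides, which do not interfere and make the lactone carbonyl less electrophilic toward the aqueous base.

Step 12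
Reactants: 17 3-[(1E,3E)-4-{(2R,3R,5R)-3-[(tert-butyldimethylsilyl)oxy]-5-methyloxolan-2-yl}buta-1,3-dien-1-yl]-5-chloro-6,8-dihydroxy-1H-isochromen-1-one
Product: 18 5-chloro-6,8-dihydroxy-3-[(1E,3E)-4-[(2R,3R,5R)-3-hydroxy-5-methyloxolan-2-yl]buta-1,3-dien-1-yl]-1H-isochromen-1-one
Conditions: HF·pyridine, pyridine, THF, 0 → 23 °C
Reagents that add atoms: none
Why: Fluoride-driven cleavage of the secondary silyl ether under buffered conditions, which should leave the dienylic C2–O1 bond, the diene and the lactone untouched; no stereocentre is affected.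

**Compound list**

1 | (3R,4R)-hexa-1,5-diene-3,4-diol | O[C@H](C=C)[C@H](O)C=C | starting material
2 | (3R,4R)-4-[(tert-butyldimethylsilyl)oxy]hexa-1,5-dien-3-ol | O[C@H](C=C)[C@H](O[Si](C)(C)C(C)(C)C)C=C | intermediate
3 | (3R,4R)-4-[(tert-butyldimethylsilyl)oxy]hexa-1,5-dien-3-yl acetate | CC(=O)O[C@H](C=C)[C@H](O[Si](C)(C)C(C)(C)C)C=C | intermediate
4 | dichlorotitanium alkylidene formed from 3 at the vinyl group on the silyloxy-bearing carbon (both carbinol carbons unchanged; TMEDA ligand omitted) | CC(=O)O[C@H](C=C)[C@H](O[Si](C)(C)C(C)(C)C)C=[Ti](Cl)Cl | intermediate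
5 | tert-butyl{[(2R,3R)-2-ethenyl-5-methyl-2,3-dihydrofuran-3-yl]oxy}dimethylsilane | CC1=C[C@@H](O[Si](C)(C)C(C)(C)C)[C@@H](C=C)O1 | intermediate
6 | (2R,3R)-3-[(tert-butyldimethylsilyl)oxy]-2-ethenyl-5-methyl-3,4-dihydro-2H-furan-1-ium trifluoroacetate (oxocarbenium ion) | CC1=[O+][C@H](C=C)[C@H](O[Si](C)(C)C(C)(C)C)C1.[O-]C(=O)C(F)(F)F | intermediate
7 | tert-butyl{[(2R,3R,5R)-2-ethenyl-5-methyloxolan-3-yl]oxy}dimethylsilane | C[C@@H]1C[C@@H](O[Si](C)(C)C(C)(C)C)[C@@H](C=C)O1 | intermediate
8 | 2-[(E)-2-{(2R,3R,5R)-3-[(tert-butyldimethylsilyl)oxy]-5-methyloxolan-2-yl}ethenyl]-4,4,5,5-tetramethyl-1,3,2-dioxaborolane | C[C@@H]1C[C@@H](O[Si](C)(C)C(C)(C)C)[C@@H](/C=C/B2OC(C)(C)C(C)(C)O2)O1 | intermediate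
9 | methyl 2,4-dimethoxy-6-methylbenzoate | COC(=O)c1c(C)cc(OC)cc1OC | starting material
10 | methyl 3-chloro-4,6-dimethoxy-2-methylbenzoate | COC(=O)c1c(C)c(Cl)c(OC)cc1OC | intermediate
11 | [2-chloro-3,5-dimethoxy-6-(methoxycarbonyl)phenyl]methyllithium | COC(=O)c1c(C[Li])c(Cl)c(OC)cc1OC | intermediate
12 | methyl 3-chloro-2-(3,3-diethoxy-2-oxopropyl)-4,6-dimethoxybenzoate | COC(=O)c1c(CC(=O)C(OCC)OCC)c(Cl)c(OC)cc1OC | intermediate
13 | 5-chloro-3-(diethoxymethyl)-6,8-dimethoxy-1H-isochromen-1-one | CCOC(OCC)c1cc2c(Cl)c(OC)cc(OC)c2c(=O)o1 | intermediate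
14 | 5-chloro-6,8-dimethoxy-1-oxo-1H-isochromene-3-carbaldehyde | O=Cc1cc2c(Cl)c(OC)cc(OC)c2c(=O)o1 | intermediate
15 | 5-chloro-3-[(E)-2-iodoethenyl]-6,8-dimethoxy-1H-isochromen-1-one | I/C=C/c1cc2c(Cl)c(OC)cc(OC)c2c(=O)o1 | intermediate
16 | 5-chloro-6,8-dihydroxy-3-[(E)-2-iodoethenyl]-1H-isochromen-1-one | I/C=C/c1cc2c(Cl)c(O)cc(O)c2c(=O)o1 | intermediate
17 | 3-[(1E,3E)-4-{(2R,3R,5R)-3-[(tert-butyldimethylsilyl)oxy]-5-methyloxolan-2-yl}buta-1,3-dien-1-yl]-5-chloro-6,8-dihydroxy-1H-isochromen-1-one | C[C@@H]1C[C@@H](O[Si](C)(C)C(C)(C)C)[C@@H](/C=C/C=C/c2cc3c(Cl)c(O)cc(O)c3c(=O)o2)O1 | intermediate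
18 | 5-chloro-6,8-dihydroxy-3-[(1E,3E)-4-[(2R,3R,5R)-3-hydroxy-5-methyloxolan-2-yl]buta-1,3-dien-1-yl]-1H-isochromen-1-one | C[C@@H]1C[C@@H](O)[C@@H](/C=C/C=C/c2cc3c(Cl)c(O)cc(O)c3c(=O)o2)O1 | target

**Step count and risks**

Total step count: 12. Longest linear sequence: 7 steps (steps 1, 2, 3, 4, 5, 11, 12; the isocoumarin branch, steps 6–10 then 11 and 12, is equally long).

Steps most likely to fail:

Step 3. The titanium ethylidene may exchange unproductively at the spare vinyl group, the low-valent titanium/zinc medium may reductively cleave the allylic acetate, or the carbonyl olefination may stall at an acyclic enol ether. The fallback sets out from 3 and separates the two events. Methylenation of the acetate with dimethyltitanocene Cp2TiMe2 (toluene, 65 °C) should give the isopropenyl ether tert-butyl{[(3R,4R)-4-(prop-1-en-2-yloxy)hexa-1,5-dien-3-yl]oxy}dimethylsilane F1. Ruthenium-catalysed diene ring-closing metathesis (second-generation Grubbs catalyst RuCl2(=CHPh)(H2IMes)(PCy3), toluene, 60 °C) should then join the same two carbons with loss of ethylene, again with only the five-membered closure open, and return to 5.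

Step 4. Under Brønsted acid the allylic silyloxy group may be lost with aromatization to a furan, or the facial selectivity of hydride delivery may erode. The fallback sets out from 5 and replaces protonation of the enol ether by ionization of an isolated ketal. Addition of methanol (PPTS cat., MeOH, 0 °C) should give the methyl ketal tert-butyl{[(2R,3R)-2-ethenyl-5-methoxy-5-methyloxolan-3-yl]oxy}dimethylsilane F2 as an anomer mixture. Both anomers should converge on the same oxocarbenium ion when ionized by a Lewis acid at low temperature with the silane already present (Et3SiH, BF3·OEt2, CH2Cl2, −78 °C; reductive deoxygenation of a ketal), returning to 7.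

Step 5. Cross-metathesis at the hindered allylic ether position may be slow, the vinylboronate may homodimerize, or the alkene geometry may be poorly controlled. The fallback sets out from 7 and builds the alkenylboronate from a carbonyl group instead. Ozonolysis (O3, CH2Cl2, −78 °C; PPh3) should give the aldehyde (2S,3R,5R)-3-[(tert-butyldimethylsilyl)oxy]-5-methyloxolane-2-carbaldehyde F3, used crude to avoid epimerization at C2. The boron variant of the Takai olefination (Cl2CHBpin, CrCl2, LiI, THF, 23 °C) should then return to 8 as the (E)-isomer.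

**Further compounds**

F1 | step 3 | tert-butyl{[(3R,4R)-4-(prop-1-en-2-yloxy)hexa-1,5-dien-3-yl]oxy}dimethylsilane | CC(=C)O[C@H](C=C)[C@H](O[Si](C)(C)C(C)(C)C)C=C
F2 | step 4 | tert-butyl{[(2R,3R)-2-ethenyl-5-methoxy-5-methyloxolan-3-yl]oxy}dimethylsilane (anomer mixture) | COC1(C)C[C@@H](O[Si](C)(C)C(C)(C)C)[C@@H](C=C)O1
F3 | step 5 | (2S,3R,5R)-3-[(tert-butyldimethylsilyl)oxy]-5-methyloxolane-2-carbaldehyde | C[C@@H]1C[C@@H](O[Si](C)(C)C(C)(C)C)[C@@H](C=O)O1
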